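**Assumption:** the target is taken exactly as the SMILES reads: 4R (butenolide C5), C6=C7 Z (C24H2OH cis to C5), C10=C11 E. Labels used below: C1 lactone C=O, C2 ring =CH, C3 ring carbon bearing C25H2OH, C4 stereocentre, C5 CH2, C6=C7, C24 = CH2OH on C7, C8–C9, C10=C11.

## Retrosynthetic overview

1. Target ⇐ bis-TBDPS ether ⇐ oxidative lactonisation of a (Z)-ene-1,4-diol (C1–OH/C4–OH). The final butenolide is the last ring formed; the cyclohexene ring is bought in dihydro-β-ionone.
2. C6=C7 (Z) ⇐ Still–Gennari olefination of a C1–C6 aldehyde with an α-alkylated phosphonoacetate carrying C7, C24 and the C8–C23 chain.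
3. C4 (R) ⇐ catalytic asymmetric Mukaiyama acetate aldol on a Z-enal.
4. Z-enal ⇐ 4-(hydroxymethyl)butenolide (a temporary ring from dihydroxyacetone, formed first and opened in Step 3 to fix C1/C4 cis), via a lipase that differentiates the two primary allylic hydroxyls.
5. Side chain ⇐ dihydro-β-ionone → terminal alkyne → Zr-catalysed carboalumination/ethylene oxide → E-homoallylic iodide.

## Route

**Step 1**
Reactants: 1, 1,3-dihydroxyacetone (commercial dimer); 2, ethyl (triphenylphosphoranylidene)acetate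
Product: 3, 4-(hydroxymethyl)furan-2(5H)-one
Conditions: CH2Cl2, rt, 16 h
Reagents that add atoms: none
Why: Wittig olefination of the ketone; the CH2OH cis to the ester lactonises spontaneously, so the ring locks the future C1 and C4 cis across C2=C3.

**Step 2**
Reactants: 3
Product: 4, 4-{[(tert-butyldiphenylsilyl)oxy]methyl}furan-2(5H)-one
Conditions: TBDPSCl, imidazole, DMF, 0 °C → rt
Reagents that add atoms: TBDPSCl, CC(C)(C)[Si](Cl)(c1ccccc1)c1ccccc1
Why: Standard silylation of the primary alcohol (C25–OH); TBDPS survives every later step until the final HF treatment.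

**Step 3**
Reactants: 4
Product: 5, (2E)-2-{[(tert-butyldiphenylsilyl)oxy]methyl}but-2-ene-1,4-diol (the two free CH2OH groups are cis)
Conditions: DIBAL-H (3 eq), CH2Cl2, −78 → 0 °C; Rochelle salt
Reagents that add atoms: none
Why: 1,2-reduction of the unsaturated lactone to the diol; the olefin geometry is inherited from the ring.

**Step 4**
Reactants: 5
Product: 6, (2E)-3-{[(tert-butyldiphenylsilyl)oxy]methyl}-4-hydroxybut-2-en-1-yl acetate (C1–OAc, C4–OH free)
Conditions: lipase (immobilised Candida antarctica lipase B or Burkholderia cepacia lipase), vinyl acetate, MTBE, 25 °C, stop at mono-acetate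
Reagents that add atoms: vinyl acetate, C=COC(C)=O
Why: Lipase (serine hydrolase, EC 3.1.1.3) transesterification is irreversible with the enol ester and acylates only the unhindered CH2OH on the =CH carbon; the CH2OH next to the branched carbon stays free, which decides which carbon becomes C4 and which becomes C1.

**Step 5**
Reactants: 6
Product: 7, (2Z)-4-acetoxy-2-{[(tert-butyldiphenylsilyl)oxy]methyl}but-2-enal
Conditions: activated MnO2, CH2Cl2, rt
Reagents that add atoms: none
Why: Neutral allylic oxidation of the remaining primary allylic alcohol; no acid or base is present to isomerise the enal.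

**Step 6**
Reactants: 7; 8, 1-methoxy-1-(trimethylsilyloxy)ethene (methyl acetate TMS ketene acetal)
Product: 9, methyl (3R,4Z)-6-acetoxy-4-{[(tert-butyldiphenylsilyl)oxy]methyl}-3-hydroxyhex-4-enoate
Conditions: Carreira Ti(IV)/binaphthyl Schiff-base/3,5-di-tert-butylsalicylate catalyst (5 mol %), Et2O, −10 °C; then 1 M HCl/THF to cleave the O-TMS
Reagents that add atoms: none
Why: Catalytic asymmetric Mukaiyama acetate aldol, which performs best on enals; the catalyst antipode that directs the ketene acetal to the Re face of the formyl group is used, which sets C4 as R (expected ≥95% ee, confirmed by Mosher ester).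

**Step 7**
Reactants: 9
Product: 10, methyl (3R,4Z)-4-{[(tert-butyldiphenylsilyl)oxy]methyl}-3,6-dihydroxyhex-4-enoate
Conditions: K2CO3, MeOH, 0 °C
Reagents that add atoms: none
Why: Mild methanolysis of the acetate; the methyl ester is degenerate in MeOH, neither hydroxyl can lactonise onto it (4- or 7-membered ring), and C4 is not enolisable.

**Step 8**
Reactants: 10
Product: 11, methyl (3R,4Z)-4-{[(tert-butyldiphenylsilyl)oxy]methyl}-3,6-bis[(triethylsilyl)oxy]hex-4-enoate
Conditions: TESOTf (2.5 eq), 2,6-lutidine, CH2Cl2, −78 °C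
Reagents that add atoms: TESOTf, CC[Si](CC)(CC)OS(=O)(=O)C(F)(F)F
Why: Silylation of both C1–OH and the hindered C4–OH with a group that can later be removed selectively in the presence of TBDPS.

**Step 9**
Reactants: 11
Product: 12, (3R,4Z)-4-{[(tert-butyldiphenylsilyl)oxy]methyl}-3,6-bis[(triethylsilyl)oxy]hex-4-enal (C6 aldehyde)
Conditions: DIBAL-H (1.1 eq), CH2Cl2, −78 °C; MeOH quench, Rochelle salt
Reagents that add atoms: none
Why: Partial reduction of a β-silyloxy methyl ester stops at the aldehyde at −78 °C; the aldehyde is used directly.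

**Step 10**
Reactants: 13, dihydro-β-ionone [4-(2,6,6-trimethylcyclohex-1-en-1-yl)butan-2-one]
Product: 14, 4-(2,6,6-trimethylcyclohex-1-en-1-yl)but-1-yne
Conditions: LDA, THF, −78 °C; ClP(O)(OEt)2, −78 °C → rt; then LDA (2.3 eq), −78 °C → rt
Reagents that add atoms: none
Why: Negishi methyl ketone → terminal alkyne conversion: kinetic enolate, enol phosphate, then β-elimination.

**Step 11**
Reactants: 14
Product: 15, (3E)-4-methyl-6-(2,6,6-trimethylcyclohex-1-en-1-yl)hex-3-en-1-ol
Conditions: Me3Al (2 eq), Cp2ZrCl2 (0.25 eq), CH2Cl2, rt; then n-BuLi, −78 °C; ethylene oxide, THF, −78 °C → rt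
Reagents that add atoms: trimethylaluminium, C[Al](C)C; ethylene oxide, C1CO1
Why: Negishi Zr-catalysed carboalumination adds Me–Al syn across the alkyne (>98% stereoselective, about 95:5 regioselective); the alkenylalanate opens the epoxide with retention, giving the E-trisubstituted C10=C11 olefin.

**Step 12**
Reactants: 15
Product: 16, 2-[(3E)-6-iodo-3-methylhex-3-en-1-yl]-1,3,3-trimethylcyclohex-1-ene
Conditions: I2, PPh3, imidazole, CH2Cl2, 0 °C
Reagents that add atoms: iodine, II
Why: Appel-type iodination of the primary alcohol under neutral conditions; the olefins are untouched.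

**Step 13**
Reactants: 16; 17, methyl bis(2,2,2-trifluoroethyl)phosphonoacetate (2.5 eq)
Product: 18, methyl (5E)-2-[bis(2,2,2-trifluoroethoxy)phosphoryl]-6-methyl-8-(2,6,6-trimethylcyclohex-1-en-1-yl)oct-5-enoate (racemic at the P-bearing carbon, which becomes sp2 in Step 14)
Conditions: NaH (2.4 eq), DMF, 0 → 50 °C
Reagents that add atoms: none
Why: SN2 alkylation of the soft phosphonoacetate anion with a primary iodide; excess phosphonate suppresses dialkylation and its low basicity disfavours E2.

**Step 14**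
Reactants: 18 (1.3 eq); 12
Product: 19, C24 methyl ester of 1,4-di-O-TES-25-O-TBDPS seco-neomanoalide: methyl (2Z)-enoate with CO2Me on C7 cis to C5, 4R
Conditions: KHMDS, 18-crown-6, THF, −78 °C
Reagents that add atoms: none
Why: Still–Gennari modification of the Horner–Wadsworth–Emmons reaction; kinetic elimination from the electron-poor phosphonate places the ester cis to the aldehyde-derived carbon (Z). C4 is not involved.

**Step 15**
Reactants: 19
Product: 20, (6Z)-allylic alcohol (C24–OH free; C1–OTES, C4–OTES, C25–OTBDPS)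
Conditions: DIBAL-H (2.5 eq), CH2Cl2, −78 °C
Reagents that add atoms: none
Why: 1,2-reduction of the enoate to the allylic alcohol; silyl ethers and olefin geometry are unaffected.

**Step 16**
Reactants: 20
Product: 21, 24,25-bis-O-TBDPS-1,4-bis-O-TES tetraol
Conditions: TBDPSCl, imidazole, DMF, rt
Reagents that add atoms: TBDPSCl, CC(C)(C)[Si](Cl)(c1ccccc1)c1ccccc1
Why: Silylation of the only free hydroxyl, so that C24–OH is masked during the oxidation in Step 18.

**Step 17**
Reactants: 21
Product: 22, (4R)-1,4-diol (C1–OH and C4–OH free, cis across C2=C3; C24 and C25 as TBDPS ethers)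
Conditions: PPTS (cat.), MeOH/CH2Cl2, 0 °C → rt
Reagents that add atoms: none
Why: Acid-catalysed methanolysis removes TES ethers orders of magnitude faster than TBDPS ethers, so the cleavage is selective.

**Step 18**
Reactants: 22
Product: 23, 24,25-bis-O-TBDPS-(6Z)-neomanoalide
Conditions: TEMPO (0.2 eq), PhI(OAc)2 (2.5 eq), CH2Cl2, rt
Reagents that add atoms: none
Why: TEMPO/BAIB oxidative lactonisation: the oxoammonium oxidises only the primary allylic C1–OH, the cis γ-hydroxy enal closes to the lactol, and the lactol is oxidised to the butenolide. The C4–O bond is never broken, so R is retained.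

**Step 19**
Reactants: 23
Product: 24, (6Z)-neomanoalide
Conditions: HF·pyridine, pyridine/THF, 0 °C → rt
Reagents that add atoms: none
Why: Acidic fluoride desilylation of both primary TBDPS ethers; this avoids the basic conditions that could epimerise the butenolide γ-carbon.

## Compound list

1 | 1,3-dihydroxyacetone (as dimer) | OCC(=O)CO | starting material
2 | ethyl (triphenylphosphoranylidene)acetate | CCOC(=O)C=P(c1ccccc1)(c1ccccc1)c1ccccc1 | starting material
3 | 4-(hydroxymethyl)furan-2(5H)-one | O=C1OCC(CO)=C1 | intermediate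
4 | 4-(TBDPS-oxymethyl)furan-2(5H)-one | O=C1OCC(CO[Si](c2ccccc2)(c2ccccc2)C(C)(C)C)=C1 | intermediate
5 | (2E)-2-(TBDPS-oxymethyl)but-2-ene-1,4-diol | OC/C(CO[Si](c1ccccc1)(c1ccccc1)C(C)(C)C)=C\CO | intermediate
6 | (2E)-3-(TBDPS-oxymethyl)-4-hydroxybut-2-en-1-yl acetate | OC/C(CO[Si](c1ccccc1)(c1ccccc1)C(C)(C)C)=C\COC(C)=O | intermediate
7 | (2Z)-4-acetoxy-2-(TBDPS-oxymethyl)but-2-enal | O=C/C(CO[Si](c1ccccc1)(c1ccccc1)C(C)(C)C)=C\COC(C)=O | intermediate
8 | 1-methoxy-1-(trimethylsilyloxy)ethene | C=C(OC)O[Si](C)(C)C | starting material (commercial, or one operation from methyl acetate)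
9 | methyl (3R,4Z)-6-acetoxy-4-(TBDPS-oxymethyl)-3-hydroxyhex-4-enoate | COC(=O)C[C@@H](O)/C(CO[Si](c1ccccc1)(c1ccccc1)C(C)(C)C)=C\COC(C)=O | intermediate
10 | methyl (3R,4Z)-4-(TBDPS-oxymethyl)-3,6-dihydroxyhex-4-enoate | COC(=O)C[C@@H](O)/C(CO[Si](c1ccccc1)(c1ccccc1)C(C)(C)C)=C\CO | intermediate
11 | methyl (3R,4Z)-4-(TBDPS-oxymethyl)-3,6-bis(TES-oxy)hex-4-enoate | COC(=O)C[C@@H](O[Si](CC)(CC)CC)/C(CO[Si](c1ccccc1)(c1ccccc1)C(C)(C)C)=C\CO[Si](CC)(CC)CC | intermediate
12 | (3R,4Z)-4-(TBDPS-oxymethyl)-3,6-bis(TES-oxy)hex-4-enal | O=CC[C@@H](O[Si](CC)(CC)CC)/C(CO[Si](c1ccccc1)(c1ccccc1)C(C)(C)C)=C\CO[Si](CC)(CC)CC | intermediate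
13 | dihydro-β-ionone | CC(=O)CCC1=C(C)CCCC1(C)C | starting material
14 | 4-(2,6,6-trimethylcyclohex-1-en-1-yl)but-1-yne | C#CCCC1=C(C)CCCC1(C)C | intermediate
15 | (3E)-4-methyl-6-(2,6,6-trimethylcyclohex-1-en-1-yl)hex-3-en-1-ol | OCC/C=C(\C)CCC1=C(C)CCCC1(C)C | intermediate
16 | 2-[(3E)-6-iodo-3-methylhex-3-en-1-yl]-1,3,3-trimethylcyclohex-1-ene | ICC/C=C(\C)CCC1=C(C)CCCC1(C)C | intermediate
17 | methyl bis(2,2,2-trifluoroethyl)phosphonoacetate | COC(=O)CP(=O)(OCC(F)(F)F)OCC(F)(F)F | starting material
18 | methyl (5E)-2-[bis(2,2,2-trifluoroethoxy)phosphoryl]-6-methyl-8-(2,6,6-trimethylcyclohex-1-en-1-yl)oct-5-enoate (racemic) | COC(=O)C(CC/C=C(\C)CCC1=C(C)CCCC1(C)C)P(=O)(OCC(F)(F)F)OCC(F)(F)F | intermediate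
19 | C24 methyl ester, 1,4-bis-O-TES, 25-O-TBDPS (4R,6Z,10E) | CC1=C(CC/C(C)=C/CC/C(=C/C[C@@H](O[Si](CC)(CC)CC)/C(CO[Si](c2ccccc2)(c2ccccc2)C(C)(C)C)=C\CO[Si](CC)(CC)CC)C(=O)OC)C(C)(C)CCC1 | intermediate
20 | C24 alcohol, 1,4-bis-O-TES, 25-O-TBDPS | CC1=C(CC/C(C)=C/CC/C(=C/C[C@@H](O[Si](CC)(CC)CC)/C(CO[Si](c2ccccc2)(c2ccccc2)C(C)(C)C)=C\CO[Si](CC)(CC)CC)CO)C(C)(C)CCC1 | intermediate
21 | 24,25-bis-O-TBDPS, 1,4-bis-O-TES | CC1=C(CC/C(C)=C/CC/C(=C/C[C@@H](O[Si](CC)(CC)CC)/C(CO[Si](c2ccccc2)(c2ccccc2)C(C)(C)C)=C\CO[Si](CC)(CC)CC)CO[Si](c2ccccc2)(c2ccccc2)C(C)(C)C)C(C)(C)CCC1 | intermediate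
22 | 24,25-bis-O-TBDPS 1,4-diol | CC1=C(CC/C(C)=C/CC/C(=C/C[C@@H](O)/C(CO[Si](c2ccccc2)(c2ccccc2)C(C)(C)C)=C\CO)CO[Si](c2ccccc2)(c2ccccc2)C(C)(C)C)C(C)(C)CCC1 | intermediate
23 | 24,25-bis-O-TBDPS-(6Z)-neomanoalide | CC1=C(CC/C(C)=C/CC/C(=C/C[C@H]2OC(=O)C=C2CO[Si](c3ccccc3)(c3ccccc3)C(C)(C)C)CO[Si](c3ccccc3)(c3ccccc3)C(C)(C)C)C(C)(C)CCC1 | intermediate
24 | (6Z)-neomanoalide, (5R)-4-(hydroxymethyl)-5-[(2Z,6E)-3-(hydroxymethyl)-7-methyl-9-(2,6,6-trimethylcyclohex-1-en-1-yl)nona-2,6-dien-1-yl]furan-2(5H)-one | CC1=C(CC/C(C)=C/CC/C(=C/C[C@H]2OC(=O)C=C2CO)CO)C(C)(C)CCC1 | target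

## Summary

Total steps: 19. Longest linear sequence: 15 (Steps 1–9, then 14–19); the side-chain branch is Steps 10–13.

Steps most likely to fail, with fallbacks:

1. **Step 6 (asymmetric aldol on a hindered, α-branched Z-enal; ee or conversion may fall short).** Fallback: run the aldol racemically (BF3·OEt2), oxidise the carbinol to the β-keto ester (Dess–Martin), and set C4 by enantioselective ketone reduction instead, using (S)-Me-CBS/catecholborane with the alkenyl as the large group to give the R alcohol. This rejoins the route at 9.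

2. **Step 14 (Still–Gennari: Z/E ratio with the long α-substituent, or β-elimination of the silyloxy aldehyde).** Fallback: enforce the geometry with a ring.
   - Allylate enal 7 with (R)-BINOL/Ti(OiPr)4 and allyltributyltin (Re-face addition, giving the R homoallylic alcohol).
   - Esterify C4–OH with the 2-substituted acrylic acid made from 16 (phosphonoacetate alkylation, HWE with formaldehyde, saponification).
   - Close the 3-alkyl-5,6-dihydropyran-2-one by ring-closing metathesis (Grubbs II); C6=C7 is then necessarily Z.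
   - Open with DIBAL to the C24/C4 diol and continue as in Steps 16–19, after exchanging the C1 acetate for TES.

3. **Step 18 (oxidative lactonisation; the intermediate lactol can dehydrate to a furan, or the secondary alcohol can over-oxidise).** Fallback: avoid the lactol altogether.
   - From 21, remove only the primary C1–OTES.
   - Oxidise C1 stepwise: MnO2 to the enal, then Pinnick oxidation to the acid.
   - Cleave the C4–OTES with acid, so that the cis γ-hydroxy acid lactonises spontaneously to 23.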